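## Retrosynthetic overview

1. The target is epicatechin-(4β→6)-epiafzelechin-(4β→8)-epicatechin-(4β→6)-epicatechin (top, second, third and bottom unit; flavan numbering, rings A/B/C in each unit). The last step is hydrogenolysis of 16 benzyl ethers and 4 blocking bromines.
2. The two lower interflavan bonds (C4 of the second unit to C8 of the third, C4 of the third to C6 of the bottom unit) are cut first. They are made top-down by Friedel–Crafts couplings of bromine-capped 4-(2-ethoxyethoxy) electrophiles (from DDQ) with benzylated epicatechin and its 8-bromide, and close no ring.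
3. Key disconnection: C4 of the top unit is a diarylmethine carbon held between two phloroglucinol-type rings, C4a of its own ring A and C6 of ring A of the epiafzelechin unit. It is therefore traced back to an aldehyde carbon acting as a 1,1-dielectrophile. Cutting C4–C4a and C4–C6 gives the acyclic aldehyde 11 (O1–C2 aryl ether, C2 and C3 already set) and 8-bromo-tri-O-benzylepiafzelechin 14.
4. Aldehyde 11 comes from an Evans syn-glycolate aldol (C2, C3), Weinreb amide formation, copper-catalysed O-arylation with retention (O1–C8a), dibromination (caps the later C6/C8 and leaves one ortho carbon) and iBu2AlH reduction.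
5. Ring order: all aromatic rings and rings C of the second, third and bottom units are bought with epiafzelechin, epicatechin and the aromatic building blocks. Ring C of the top unit is the only skeletal ring made (step 9), and no ring is closed after it.

Key step: step 9

Assumption: (−)-epiafzelechin (12) and 1,3-bis(benzyloxy)-5-iodobenzene (8) are taken as catalogue compounds; benzyl ethers are the only hydroxyl protecting group and aryl bromine is used as a blocking group that hydrogenolysis removes.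

## Route

Step 1
Reactants: 1 (S)-4-benzyl-1,3-oxazolidin-2-one; 2 (benzyloxy)acetyl chloride
Product: 3 (S)-4-benzyl-3-[(benzyloxy)acetyl]-1,3-oxazolidin-2-one
Conditions: nBuLi, THF, −78 °C; then 2, −78 → 0 °C
Reagents that add atoms: none
Why: N-acylation of the lithiated Evans oxazolidinone by the acid chloride, which touches no stereocenter.

Step 2
Reactants: 3 (S)-4-benzyl-3-[(benzyloxy)acetyl]-1,3-oxazolidin-2-one; 4 3,4-bis(benzyloxy)benzaldehyde
Product: 6 (S)-4-benzyl-3-[(2S,3R)-2-(benzyloxy)-3-[3,4-bis(benzyloxy)phenyl]-3-hydroxypropanoyl]-1,3-oxazolidin-2-one, via dibutylboron Z-enolate 5 (not isolated)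
Conditions: Bu2BOTf, Et3N, CH2Cl2, −78 → 0 °C; then 4, −78 → 0 °C; aq. NaH2PO4/Na2HPO4 (pH 7), MeOH, H2O2
Reagents that add atoms: none
Why: Evans syn-aldol reaction, in which the Z-boron enolate reacts through a closed Zimmerman–Traxler transition state on the face away from the 4-benzyl group, so that the auxiliary sets both new stereocenters (2S,3R, the later 2,3-cis pair C3/C2 of the top unit).

Step 3
Reactants: 6 syn-aldol adduct
Product: 7 (2S,3R)-2-(benzyloxy)-3-[3,4-bis(benzyloxy)phenyl]-3-hydroxy-N-methoxy-N-methylpropanamide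
Conditions: MeNH(OMe)·HCl, AlMe3, CH2Cl2, −20 → 0 °C; aqueous potassium sodium tartrate
Reagents that add atoms: N,O-dimethylhydroxylamine hydrochloride, CNOC.Cl
Why: Weinreb transamidation (aluminium amide aminolysis of the imide, assisted by the free β-hydroxyl) should remove the auxiliary without epimerization and give a carbonyl group that resists retro-aldol cleavage and can later be reduced to the aldehyde.

Step 4
Reactants: 7 β-hydroxy Weinreb amide; 8 1,3-bis(benzyloxy)-5-iodobenzene
Product: 9 (2S,3R)-2-(benzyloxy)-3-[3,4-bis(benzyloxy)phenyl]-3-[3,5-bis(benzyloxy)phenoxy]-N-methoxy-N-methylpropanamide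
Conditions: CuI (10 mol %), 3,4,7,8-tetramethyl-1,10-phenanthroline (20 mol %), Cs2CO3, toluene, 90 °C
Reagents that add atoms: none
Why: Ullmann-type copper-catalysed C–O coupling of a secondary benzylic alcohol with an aryl iodide, in which the C–O bond at the stereocenter is not broken, so the later C2 keeps its configuration while the O1–C8a bond is made.

Step 5
Reactants: 9 aryl ether
Product: 10 (2S,3R)-2-(benzyloxy)-3-[3,4-bis(benzyloxy)phenyl]-3-[3,5-bis(benzyloxy)-2,4-dibromophenoxy]-N-methoxy-N-methylpropanamide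
Conditions: NBS (2.05 equiv), CH2Cl2, −78 → −20 °C
Reagents that add atoms: N-bromosuccinimide, O=C1CCC(=O)N1Br
Why: Electrophilic aromatic bromination, in which the phloroglucinol triether ring should react far faster than the catechol ring and take up two bromines (para and one ortho to the bulky sec-alkoxy group), leaving exactly one free ortho carbon for the ring closure and capping the later C6 and C8.

Step 6
Reactants: 10 dibromo Weinreb amide
Product: 11 (2S,3R)-2-(benzyloxy)-3-[3,4-bis(benzyloxy)phenyl]-3-[3,5-bis(benzyloxy)-2,4-dibromophenoxy]propanal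
Conditions: iBu2AlH, THF, −78 °C; aqueous potassium sodium tartrate; used crude
Reagents that add atoms: none
Why: Reduction of a Weinreb amide by iBu2AlH stops at the aldehyde through the chelated tetrahedral intermediate, and the α-alkoxy stereocenter should survive at low temperature.

Step 7
Reactants: 12 (−)-epiafzelechin
Product: 13 5,7,4′-tri-O-benzyl-(−)-epiafzelechin
Conditions: BnBr, K2CO3, DMF, 0 °C → rt
Reagents that add atoms: benzyl bromide, BrCc1ccccc1
Why: Williamson ether synthesis under carbonate conditions alkylates the three phenols and leaves the secondary 3-OH free.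

Step 8
Reactants: 13 5,7,4′-tri-O-benzyl-(−)-epiafzelechin
Product: 14 8-bromo-5,7,4′-tri-O-benzyl-(−)-epiafzelechin
Conditions: NBS (1.0 equiv), CH2Cl2, −78 °C → rt
Reagents that add atoms: N-bromosuccinimide, O=C1CCC(=O)N1Br
Why: Electrophilic aromatic bromination of 5,7-di-O-benzylflavans is C8-selective (C8 lies between O1 and one OBn, C6 between two OBn), so C6 remains the only nucleophilic carbon.

Step 9
Reactants: 11 aldehyde; 14 8-bromo-5,7,4′-tri-O-benzyl-(−)-epiafzelechin
Product: 17 protected dimer 3-O-benzyl-6,8-dibromo-5,7,3′,4′-tetra-O-benzylepicatechin-(4β→6)-8-bromo-5,7,4′-tri-O-benzylepiafzelechin, via flavan-4-ol 15 (not isolated), via C4 benzylic cation 16 (not isolated)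
Conditions: BF3·OEt2 (2 equiv), CH2Cl2, −78 → −30 °C; 11 added slowly to 14 (1.3 equiv)
Reagents that add atoms: none
Why: Proposed new method: BF3 activates the aldehyde of 11, whose carbonyl carbon (the later C4) is attacked by the only unsubstituted ortho carbon of the tethered dibromo-dibenzyloxyphenyl ether (6-exo-trig Friedel–Crafts hydroxyalkylation, C4–C4a bond, closing ring C of the top unit) to give the leucocyanidin-type 4-ol 15, which BF3 ionizes to the cation 16, stabilized by O1 and the 5- and 7-benzyloxy groups, and C6 of 14 then adds to C4. The closest known reaction types are the acid-promoted cyclization of 3-aryloxypropanals to chroman-4-ols, the double arylation of aldehydes by electron-rich arenes, and the Lewis-acid coupling of 4-oxygenated flavan-3-ols (the biogenetic flavan-3,4-diol route) with 8-bromo-blocked flavan nucleophiles, merged here into one annulative bis-arylation. C2 and C3 come unchanged from 11, and the new stereocenter C4 is set under substrate control, the nucleophile adding to the planar cation on the β face, anti to the α-oriented 3-benzyloxy and 2-aryl groups (3,4-trans, 4β), as in epicatechin-type couplings. The step needs regioselectivity on the nucleophile, which the 8-bromine of 14 secures (only C6 is free), a single ring-closure site, which the ortho bromine of the aryl ether secures, and no chain growth, which the bromines at C6 and C8 of the new ring A secure. Should 14 attack the aldehyde first, ionization of the resulting diarylcarbinol and six-membered cyclization onto the aryl ether should lead to the same product.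

Step 10
Reactants: 17 protected dimer
Product: 18 protected dimer bearing a 4β-(2-ethoxyethoxy) group at C4 of the epiafzelechin unit
Conditions: DDQ (2 equiv), 2-ethoxyethanol, CH2Cl2, rt
Reagents that add atoms: 2-ethoxyethanol, CCOCCO
Why: DDQ benzylic oxidation (hydride abstraction) at the only methylene C4 of 17 with capture of the cation by the alcohol anti to the 3-OH (4β), the C4 methine of the top unit being shielded by two fully substituted rings and attached to a bromine-deactivated ring A.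

Step 11
Reactants: 19 (−)-epicatechin
Product: 20 5,7,3′,4′-tetra-O-benzyl-(−)-epicatechin
Conditions: BnBr, K2CO3, DMF, 0 °C → rt
Reagents that add atoms: benzyl bromide, BrCc1ccccc1
Why: Williamson ether synthesis of the four phenols, the secondary 3-OH staying free.

Step 12
Reactants: 18 dimer electrophile; 20 5,7,3′,4′-tetra-O-benzyl-(−)-epicatechin
Product: 21 protected trimer 3-O-benzyl-6,8-dibromo-5,7,3′,4′-tetra-O-benzylepicatechin-(4β→6)-8-bromo-5,7,4′-tri-O-benzylepiafzelechin-(4β→8)-5,7,3′,4′-tetra-O-benzylepicatechin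
Conditions: TMSOTf (0.2 equiv), CH2Cl2, −78 °C; 20 (3 equiv)
Reagents that add atoms: none
Why: Lewis-acid-catalysed Friedel–Crafts flavan coupling, in which the cation from the 4-(2-ethoxyethoxy) group is captured by C8 of 20 (the more nucleophilic ring-A carbon) on the β face anti to the 3-OH (4β→8), while the fully capped electrophile cannot self-condense.

Step 13
Reactants: 21 protected trimer
Product: 22 protected trimer bearing a 4β-(2-ethoxyethoxy) group at C4 of the third unit
Conditions: DDQ (2 equiv), 2-ethoxyethanol, CH2Cl2, rt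
Reagents that add atoms: 2-ethoxyethanol, CCOCCO
Why: DDQ benzylic oxidation at the only remaining methylene C4, that of the electron-rich unbrominated third unit, with trapping by the alcohol anti to the 3-OH (4β).

Step 14
Reactants: 20 5,7,3′,4′-tetra-O-benzyl-(−)-epicatechin
Product: 23 8-bromo-5,7,3′,4′-tetra-O-benzyl-(−)-epicatechin
Conditions: NBS (1.0 equiv), CH2Cl2, −78 °C → rt
Reagents that add atoms: N-bromosuccinimide, O=C1CCC(=O)N1Br
Why: C8-selective electrophilic aromatic bromination, which blocks C8 so that the bottom unit can be attacked only at C6.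

Step 15
Reactants: 22 trimer electrophile; 23 8-bromo-5,7,3′,4′-tetra-O-benzyl-(−)-epicatechin
Product: 24 protected tetramer (16 benzyl ethers, bromine at C6 and C8 of the top unit and at C8 of the second and bottom units)
Conditions: TMSOTf (0.2 equiv), CH2Cl2, −78 → −40 °C; 23 (4 equiv)
Reagents that add atoms: none
Why: Lewis-acid-catalysed Friedel–Crafts flavan coupling, in which the C4 cation of the third unit is captured on its β face (anti to 3-OH) by C6 of 23, the only free ring-A carbon of the nucleophile (4β→6).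

Step 16
Reactants: 24 protected tetramer
Product: 25 epicatechin-(4β→6)-epiafzelechin-(4β→8)-epicatechin-(4β→6)-epicatechin (CNP0103636.1)
Conditions: H2 (1 atm), Pd(OH)2/C, Et3N, THF/MeOH/H2O, rt
Reagents that add atoms: none
Why: Palladium-catalysed hydrogenolysis should cleave the 16 benzyl ethers and the four aryl C–Br bonds in one operation, Et3N taking up HBr so that the acid-labile interflavan bonds and all stereocenters are left untouched.

## Compound list

1 | (S)-4-benzyl-1,3-oxazolidin-2-one | O=C1N[C@@H](Cc2ccccc2)CO1 | starting material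
2 | (benzyloxy)acetyl chloride | O=C(Cl)COCc1ccccc1 | starting material
3 | (S)-4-benzyl-3-[(benzyloxy)acetyl]-1,3-oxazolidin-2-one | O=C(COCc1ccccc1)N1[C@@H](Cc2ccccc2)COC1=O | intermediate
4 | 3,4-bis(benzyloxy)benzaldehyde | O=Cc1ccc(OCc2ccccc2)c(OCc2ccccc2)c1 | starting material
5 | dibutylboron (Z)-enolate of 3 | CCCCB(CCCC)O/C(=C\OCc1ccccc1)N1[C@@H](Cc2ccccc2)COC1=O | intermediate (not isolated)
6 | (S)-4-benzyl-3-[(2S,3R)-2-(benzyloxy)-3-[3,4-bis(benzyloxy)phenyl]-3-hydroxypropanoyl]-1,3-oxazolidin-2-one | O[C@H](c1ccc(OCc2ccccc2)c(OCc2ccccc2)c1)[C@H](OCc1ccccc1)C(=O)N1[C@@H](Cc2ccccc2)COC1=O | intermediate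
7 | (2S,3R)-2-(benzyloxy)-3-[3,4-bis(benzyloxy)phenyl]-3-hydroxy-N-methoxy-N-methylpropanamide | O[C@H](c1ccc(OCc2ccccc2)c(OCc2ccccc2)c1)[C@H](OCc1ccccc1)C(=O)N(C)OC | intermediate
8 | 1,3-bis(benzyloxy)-5-iodobenzene | Ic1cc(OCc2ccccc2)cc(OCc2ccccc2)c1 | starting material
9 | (2S,3R)-2-(benzyloxy)-3-[3,4-bis(benzyloxy)phenyl]-3-[3,5-bis(benzyloxy)phenoxy]-N-methoxy-N-methylpropanamide | C(c1ccccc1)Oc1cc(OCc2ccccc2)cc(O[C@H](c2ccc(OCc3ccccc3)c(OCc3ccccc3)c2)[C@H](OCc2ccccc2)C(=O)N(C)OC)c1 | intermediate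
10 | (2S,3R)-2-(benzyloxy)-3-[3,4-bis(benzyloxy)phenyl]-3-[3,5-bis(benzyloxy)-2,4-dibromophenoxy]-N-methoxy-N-methylpropanamide | Brc1c(OCc2ccccc2)cc(O[C@H](c2ccc(OCc3ccccc3)c(OCc3ccccc3)c2)[C@H](OCc2ccccc2)C(=O)N(C)OC)c(Br)c1OCc1ccccc1 | intermediate
11 | (2S,3R)-2-(benzyloxy)-3-[3,4-bis(benzyloxy)phenyl]-3-[3,5-bis(benzyloxy)-2,4-dibromophenoxy]propanal | Brc1c(OCc2ccccc2)cc(O[C@H](c2ccc(OCc3ccccc3)c(OCc3ccccc3)c2)[C@H](OCc2ccccc2)C=O)c(Br)c1OCc1ccccc1 | intermediate
12 | (−)-epiafzelechin, (2R,3R)-2-(4-hydroxyphenyl)chromane-3,5,7-triol | O[C@@H]1Cc2c(O)cc(O)cc2O[C@@H]1c1ccc(O)cc1 | starting material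
13 | 5,7,4′-tri-O-benzyl-(−)-epiafzelechin, (2R,3R)-5,7-bis(benzyloxy)-2-[4-(benzyloxy)phenyl]chroman-3-ol | O[C@@H]1Cc2c(OCc3ccccc3)cc(OCc3ccccc3)cc2O[C@@H]1c1ccc(OCc2ccccc2)cc1 | intermediate
14 | 8-bromo-5,7,4′-tri-O-benzyl-(−)-epiafzelechin | O[C@@H]1Cc2c(OCc3ccccc3)cc(OCc3ccccc3)c(Br)c2O[C@@H]1c1ccc(OCc2ccccc2)cc1 | intermediate
15 | (2R,3R)-3,5,7-tris(benzyloxy)-2-[3,4-bis(benzyloxy)phenyl]-6,8-dibromochroman-4-ol (2,3-cis, both C4 epimers) | OC1c2c(OCc3ccccc3)c(Br)c(OCc3ccccc3)c(Br)c2O[C@H](c2ccc(OCc3ccccc3)c(OCc3ccccc3)c2)[C@@H]1OCc1ccccc1 | intermediate (not isolated)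
16 | C4 benzylic cation derived from 15 by loss of the 4-hydroxyl | [CH+]1c2c(OCc3ccccc3)c(Br)c(OCc3ccccc3)c(Br)c2O[C@H](c2ccc(OCc3ccccc3)c(OCc3ccccc3)c2)[C@@H]1OCc1ccccc1 | intermediate (not isolated)
17 | 3-O-benzyl-6,8-dibromo-5,7,3′,4′-tetra-O-benzylepicatechin-(4β→6)-8-bromo-5,7,4′-tri-O-benzylepiafzelechin | C(c1ccccc1)Oc1ccc([C@H]2Oc3c(Br)c(OCc4ccccc4)c([C@H]4c5c(OCc6ccccc6)c(Br)c(OCc6ccccc6)c(Br)c5O[C@H](c5ccc(OCc6ccccc6)c(OCc6ccccc6)c5)[C@@H]4OCc4ccccc4)c(OCc4ccccc4)c3C[C@H]2O)cc1 | intermediate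
18 | 17 with a 4β-(2-ethoxyethoxy) group at C4 of the epiafzelechin unit (3,4-trans) | C(c1ccccc1)Oc1ccc([C@H]2Oc3c(Br)c(OCc4ccccc4)c([C@H]4c5c(OCc6ccccc6)c(Br)c(OCc6ccccc6)c(Br)c5O[C@H](c5ccc(OCc6ccccc6)c(OCc6ccccc6)c5)[C@@H]4OCc4ccccc4)c(OCc4ccccc4)c3[C@H](OCCOCC)[C@H]2O)cc1 | intermediate
19 | (−)-epicatechin, (2R,3R)-2-(3,4-dihydroxyphenyl)chromane-3,5,7-triol | O[C@@H]1Cc2c(O)cc(O)cc2O[C@@H]1c1ccc(O)c(O)c1 | starting material
20 | 5,7,3′,4′-tetra-O-benzyl-(−)-epicatechin | O[C@@H]1Cc2c(OCc3ccccc3)cc(OCc3ccccc3)cc2O[C@@H]1c1ccc(OCc2ccccc2)c(OCc2ccccc2)c1 | intermediate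
21 | 3-O-benzyl-6,8-dibromo-5,7,3′,4′-tetra-O-benzylepicatechin-(4β→6)-8-bromo-5,7,4′-tri-O-benzylepiafzelechin-(4β→8)-5,7,3′,4′-tetra-O-benzylepicatechin | C(c1ccccc1)Oc1ccc([C@H]2Oc3c(Br)c(OCc4ccccc4)c([C@H]4c5c(OCc6ccccc6)c(Br)c(OCc6ccccc6)c(Br)c5O[C@H](c5ccc(OCc6ccccc6)c(OCc6ccccc6)c5)[C@@H]4OCc4ccccc4)c(OCc4ccccc4)c3[C@H](c3c(OCc5ccccc5)cc(OCc5ccccc5)c4c3O[C@H](c3ccc(OCc5ccccc5)c(OCc5ccccc5)c3)[C@H](O)C4)[C@H]2O)cc1 | intermediate
22 | 21 with a 4β-(2-ethoxyethoxy) group at C4 of the third unit (3,4-trans) | C(c1ccccc1)Oc1ccc([C@H]2Oc3c(Br)c(OCc4ccccc4)c([C@H]4c5c(OCc6ccccc6)c(Br)c(OCc6ccccc6)c(Br)c5O[C@H](c5ccc(OCc6ccccc6)c(OCc6ccccc6)c5)[C@@H]4OCc4ccccc4)c(OCc4ccccc4)c3[C@H](c3c(OCc5ccccc5)cc(OCc5ccccc5)c4c3O[C@H](c3ccc(OCc5ccccc5)c(OCc5ccccc5)c3)[C@H](O)[C@H]4OCCOCC)[C@H]2O)cc1 | intermediate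
23 | 8-bromo-5,7,3′,4′-tetra-O-benzyl-(−)-epicatechin | O[C@@H]1Cc2c(OCc3ccccc3)cc(OCc3ccccc3)c(Br)c2O[C@@H]1c1ccc(OCc2ccccc2)c(OCc2ccccc2)c1 | intermediate
24 | protected tetramer: 21 extended at C4 of the third unit by a 4β→6 bond to 8-bromo-5,7,3′,4′-tetra-O-benzylepicatechin | C(c1ccccc1)Oc1ccc([C@H]2Oc3c(Br)c(OCc4ccccc4)c([C@H]4c5c(OCc6ccccc6)c(Br)c(OCc6ccccc6)c(Br)c5O[C@H](c5ccc(OCc6ccccc6)c(OCc6ccccc6)c5)[C@@H]4OCc4ccccc4)c(OCc4ccccc4)c3[C@H](c3c(OCc5ccccc5)cc(OCc5ccccc5)c4c3O[C@H](c3ccc(OCc5ccccc5)c(OCc5ccccc5)c3)[C@H](O)[C@H]4c3c(OCc5ccccc5)c(Br)c4c(c3OCc5ccccc5)C[C@@H](O)[C@@H](c3ccc(OCc5ccccc5)c(OCc5ccccc5)c3)O4)[C@H]2O)cc1 | intermediate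
25 | epicatechin-(4β→6)-epiafzelechin-(4β→8)-epicatechin-(4β→6)-epicatechin (CNP0103636.1) | Oc1ccc([C@H]2Oc3cc(O)c([C@H]4c5c(O)cc(O)cc5O[C@H](c5ccc(O)c(O)c5)[C@@H]4O)c(O)c3[C@H](c3c(O)cc(O)c4c3O[C@H](c3ccc(O)c(O)c3)[C@H](O)[C@H]4c3c(O)cc4c(c3O)C[C@@H](O)[C@@H](c3ccc(O)c(O)c3)O4)[C@H]2O)cc1 | target

## Step count and risks

Total step count: 16. Longest linear sequence: 12 steps (1, 2, 3, 4, 5, 6, 9, 10, 12, 13, 15, 16).

Steps most likely to fail:

Step 9 (the proposed new method). The Lewis acid may ionize the acyclic benzylic aryl ether at C2 before the ring is closed, with loss of the phenol or of the C2 configuration. The aldehyde may lose the aryloxide by β-elimination. Capture of the C4 cation by the doubly flanked C6 of 14 may be slow, and five-membered closure onto ring B may compete. The fallback takes the top unit from the natural flavan and sets out from 20. Benzylation of the 3-OH (NaH, BnBr, DMF) would give 3,5,7,3′,4′-penta-O-benzyl-(−)-epicatechin F1. DDQ oxidation in the presence of 2-ethoxyethanol would give the 4β-(2-ethoxyethoxy) derivative F2. Dibromination with NBS (2.1 equiv) would give the 6,8-dibromo electrophile F3. TMSOTf-catalysed coupling of F3 with 14 at −78 °C (bromine-directed 4β→6 coupling of the known type) would give 17, where the route is rejoined at step 10.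

Step 4. The caesium alkoxide of 7 may undergo retro-aldol cleavage or α-epimerization at 90 °C, and a hindered secondary alcohol may couple incompletely. The fallback transfers the aryl group from boron under neutral oxidative conditions and sets out from 7. Commercial 3,5-bis(benzyloxy)phenylboronic acid would be converted with KHF2 into potassium [3,5-bis(benzyloxy)phenyl]trifluoroborate F4. Compound 7 would then be arylated with F4 in a Chan–Lam-type etherification (Cu(OAc)2, DMAP, O2, CH2Cl2, rt), again with retention at the carbinol carbon, to give 9.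

Step 13. Hydride abstraction on the hindered trimer may lose site selectivity (C2–H and the methine C4–H positions of the upper units), and the acidic hydroquinone formed may cleave interflavan bonds. The fallback brings the leaving group in with the third unit instead of oxidizing late; it sets out from 20 and 18. DDQ and 2-ethoxyethanol would convert 20 into 4β-(2-ethoxyethoxy)-5,7,3′,4′-tetra-O-benzylepicatechin F5. Exchange with 2-mercaptobenzothiazole (BF3·OEt2, CH2Cl2) would give the 4β-(benzothiazol-2-ylthio) derivative F6. Coupling of 18 with F6 (BF3·OEt2, −78 °C, the hard Lewis acid activating only the oxygen leaving group) would give the trimer thioether F7. Thiophilic activation of F7 with AgBF4 in the presence of 23 would give 24, where the route is rejoined at step 16.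

## Further compounds

F1 | step 9 | 3,5,7,3′,4′-penta-O-benzyl-(−)-epicatechin | C(c1ccccc1)O[C@@H]1Cc2c(OCc3ccccc3)cc(OCc3ccccc3)cc2O[C@@H]1c1ccc(OCc2ccccc2)c(OCc2ccccc2)c1
F2 | step 9 | 4β-(2-ethoxyethoxy)-3,5,7,3′,4′-penta-O-benzylepicatechin | C(c1ccccc1)O[C@@H]1[C@@H](OCCOCC)c2c(OCc3ccccc3)cc(OCc3ccccc3)cc2O[C@@H]1c1ccc(OCc2ccccc2)c(OCc2ccccc2)c1
F3 | step 9 | 6,8-dibromo-4β-(2-ethoxyethoxy)-3,5,7,3′,4′-penta-O-benzylepicatechin | C(c1ccccc1)O[C@@H]1[C@@H](OCCOCC)c2c(OCc3ccccc3)c(Br)c(OCc3ccccc3)c(Br)c2O[C@@H]1c1ccc(OCc2ccccc2)c(OCc2ccccc2)c1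
F4 | step 4 | potassium [3,5-bis(benzyloxy)phenyl]trifluoroborate | [K+].F[B-](F)(F)c1cc(OCc2ccccc2)cc(OCc2ccccc2)c1
F5 | step 13 | 4β-(2-ethoxyethoxy)-5,7,3′,4′-tetra-O-benzylepicatechin | O[C@@H]1[C@@H](OCCOCC)c2c(OCc3ccccc3)cc(OCc3ccccc3)cc2O[C@@H]1c1ccc(OCc2ccccc2)c(OCc2ccccc2)c1
F6 | step 13 | 4β-(benzothiazol-2-ylthio)-5,7,3′,4′-tetra-O-benzylepicatechin | O[C@@H]1[C@@H](Sc2nc3ccccc3s2)c2c(OCc3ccccc3)cc(OCc3ccccc3)cc2O[C@@H]1c1ccc(OCc2ccccc2)c(OCc2ccccc2)c1
F7 | step 13 | protected trimer 21 bearing a 4β-(benzothiazol-2-ylthio) group at C4 of the third unit | C(c1ccccc1)Oc1ccc([C@H]2Oc3c(Br)c(OCc4ccccc4)c([C@H]4c5c(OCc6ccccc6)c(Br)c(OCc6ccccc6)c(Br)c5O[C@H](c5ccc(OCc6ccccc6)c(OCc6ccccc6)c5)[C@@H]4OCc4ccccc4)c(OCc4ccccc4)c3[C@H](c3c(OCc5ccccc5)cc(OCc5ccccc5)c4c3O[C@H](c3ccc(OCc5ccccc5)c(OCc5ccccc5)c3)[C@H](O)[C@H]4Sc3nc4ccccc4s3)[C@H]2O)cc1
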